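Ring C of the target holds two heteroatoms on neighbouring alkene carbons: ring oxygen O1 on C2 and the sulfated oxygen on C3, trans across C2=C3. An oxygen nucleophile and an electrophile leave exactly this pattern when they add from opposite sides to a triple bond between C2 and C3 that is conjugated with the C4 ketone. The route therefore cuts O1–C2 and the C3–heteroatom bond back to a fully benzylated aryl alkynyl ketone whose ring A is symmetrical. One treatment with ICl should close ring C, expel a single benzyl group and place iodine at C3. C3 is the only position later converted into hydroxyl and sulfated. All phenols stay benzylated until the final hydrogenolysis.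

Key step: step 5

Assumption: the target is taken as the free hydrogen sulfate drawn in its SMILES; because such acids hydrolyse themselves, the sulfate is carried as its potassium salt and protonated only in the last operation.

Step 1
Reactants: 1 2,4,6-trihydroxybenzaldehyde; 2 benzyl bromide
Product: 3 2,4,6-tris(benzyloxy)benzaldehyde
Conditions: BnBr (3.6 equiv), K2CO3 (4.5 equiv), DMF, 60 °C
Reagents that add atoms: benzyl bromide (2), BrCc1ccccc1
Why: Williamson ether synthesis: the formyl group pulls electron density out of the ring carbons, so the three phenoxides should react at oxygen with the benzylic bromide in a dipolar aprotic solvent, and warming with excess reagent should bring the two hydrogen-bonded ortho hydroxyls to completion.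

Step 2
Reactants: 4 4-(benzyloxy)benzaldehyde; 5 dimethyl (1-diazo-2-oxopropyl)phosphonate
Product: 6 1-(benzyloxy)-4-ethynylbenzene
Conditions: 5 (1.2 equiv), K2CO3 (2 equiv), MeOH–THF, rt
Reagents that add atoms: dimethyl (1-diazo-2-oxopropyl)phosphonate (5), COP(=O)(OC)C(=[N+]=[N-])C(C)=O
Why: Seyferth–Gilbert homologation in its Ohira–Bestmann form: methanolysis of the acetyl group of 5 frees the diazomethylphosphonate anion, which adds to the non-enolisable aldehyde, and loss of dimethyl phosphate and N2 followed by a 1,2-hydrogen shift in the alkylidene carbene should give the terminal alkyne under conditions that leave the benzyl ether alone.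

Step 3
Reactants: 6 1-(benzyloxy)-4-ethynylbenzene; 3 2,4,6-tris(benzyloxy)benzaldehyde
Product: 8 1-[2,4,6-tris(benzyloxy)phenyl]-3-[4-(benzyloxy)phenyl]prop-2-yn-1-ol (racemic), via lithium acetylide 7 (not isolated)
Conditions: n-BuLi (1.05 equiv), THF, −78 °C; then 3, −78 → 0 °C; H2O quench; product used crude
Reagents that add atoms: n-butyllithium, [Li]CCCC (lithium of 7 only; nothing stays in 8)
Why: 1,2-Addition of a lithium acetylide to an aldehyde that has no α-hydrogen and no other electrophilic site; the carbinol carbon is formed without control as a racemate, which is irrelevant because step 4 flattens it, and the neutral quench protects an alcohol that ionises readily in acid.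

Step 4
Reactants: 8 1-[2,4,6-tris(benzyloxy)phenyl]-3-[4-(benzyloxy)phenyl]prop-2-yn-1-ol
Product: 9 1-[2,4,6-tris(benzyloxy)phenyl]-3-[4-(benzyloxy)phenyl]prop-2-yn-1-one
Conditions: activated MnO2 (15 equiv), CH2Cl2, rt
Reagents that add atoms: none
Why: MnO2 oxidation of a doubly activated (benzylic and propargylic) alcohol, a neutral heterogeneous method that should spare the benzyl ethers, the alkyne and the acid-sensitive carbinol and cannot overoxidise.

Step 5
Reactants: 9 1-[2,4,6-tris(benzyloxy)phenyl]-3-[4-(benzyloxy)phenyl]prop-2-yn-1-one; 10 iodine monochloride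
Product: 12 5,7-bis(benzyloxy)-2-[4-(benzyloxy)phenyl]-3-iodo-4H-chromen-4-one, via O1-benzyl oxonium chloride 11 (not isolated)
Conditions: ICl (1.05 equiv, 1.0 M in CH2Cl2, slow addition), CH2Cl2, −78 °C; aq Na2S2O3 wash
Reagents that add atoms: iodine monochloride (10), ClI
Why: ICl turns the triple bond into an iodonium-type species whose positive charge lies mainly on C2, the carbon next to the donor 4-(benzyloxy)phenyl ring; an ortho ether oxygen of ring A attacks this carbon from the side opposite iodine to give oxonium chloride 11, which chloride dealkylates at the benzylic carbon to 12. The closest known reaction type is the ICl-induced electrophilic cyclization of 2-alkoxyaryl alkynyl ketones to 3-iodochromones, an iodocyclization with dealkylation. Ring C closes in the 6-endo-dig mode by forming O1–C2, and no stereocentre arises, the anti addition surviving only as the trans relation of O1 and iodine on C2=C3. Selectivity for 6-endo over 5-exo closure (which would give an aurone-type ring) rests on aryl stabilisation of cationic character at C2 and on the inability of C3, α to the carbonyl, to carry positive charge. Selectivity for the alkyne over C–H iodination of rings A and B rests on the deactivating acyl group on ring A, on slow addition of barely more than one equivalent in the cold and on fast intramolecular capture. The two ortho oxygens are equivalent, so no regiochemical question arises in ring A, and benzyl leaves the oxonium ion more readily than a simple alkyl group, which drives the closure forward.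

Step 6
Reactants: 12 5,7-bis(benzyloxy)-2-[4-(benzyloxy)phenyl]-3-iodo-4H-chromen-4-one
Product: 15 5,7-bis(benzyloxy)-2-[4-(benzyloxy)phenyl]-3-hydroxy-4H-chromen-4-one, via C3 chloromagnesium flavone 13 (not isolated), via C3 dimethyl boronate 14 (not isolated)
Conditions: i-PrMgCl·LiCl (1.1 equiv), THF, −60 °C; B(OMe)3 (2.5 equiv), −60 → 0 °C; AcOH, 30% aq H2O2, 0 °C → rt
Reagents that add atoms: hydrogen peroxide, OO (the oxygen at C3 of 15); isopropylmagnesium chloride, CC(C)[Mg]Cl (MgCl of 13 only); trimethyl borate, COB(OC)OC (B(OMe)2 of 14 only)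
Why: Halogen–magnesium exchange with the turbo-Grignard reagent on an electron-poor alkenyl iodide should outrun carbonyl addition in the cold, C3-metalated flavones are known to persist at low temperature without expelling the O1 phenoxide, and borate trapping followed by the 1,2-migration oxidation with H2O2 in weakly acidic medium should deliver hydroxyl at C3 alone without the alkali that would open the pyrone.

Step 7
Reactants: 15 5,7-bis(benzyloxy)-2-[4-(benzyloxy)phenyl]-3-hydroxy-4H-chromen-4-one; 16 sulfur trioxide–pyridine complex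
Product: 18 potassium 5,7-bis(benzyloxy)-2-[4-(benzyloxy)phenyl]-4-oxo-4H-chromen-3-yl sulfate, via pyridinium sulfate salt 17 (not isolated)
Conditions: SO3·pyridine (3 equiv), DMF, 40 °C; aq KHCO3, 0 °C; evaporation with toluene, reversed-phase silica
Reagents that add atoms: sulfur trioxide–pyridine complex (16), [O-]S(=O)(=O)[n+]1ccccc1; potassium hydrogen carbonate, [K+].OC([O-])=O
Why: O-Sulfonation with a SO3–amine complex: the C3 enol is the only free hydroxyl of 15, so no regiochemical question arises, and exchange of pyridinium for K+ gives a salt that resists hydrolysis and carries no nitrogen base that would slow Pd/C in step 8.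

Step 8
Reactants: 18 potassium 5,7-bis(benzyloxy)-2-[4-(benzyloxy)phenyl]-4-oxo-4H-chromen-3-yl sulfate
Product: 20 kaempferol 3-O-sulfate (5,7-dihydroxy-2-(4-hydroxyphenyl)-4-oxo-4H-chromen-3-yl hydrogen sulfate), via potassium kaempferol 3-sulfate 19 (not isolated)
Conditions: H2 (1 atm), Pd/C (10 wt %), MeOH–THF, rt; filtration; Amberlite IR-120 (H+ form), MeOH–H2O, 0 °C; freeze-drying
Reagents that add atoms: none
Why: Catalytic hydrogenolysis of aryl benzyl ethers followed by cation exchange: the sulfate monoester anion is inert to H2 over Pd/C, the tetrasubstituted C2=C3 bond of the pyrone should not be reduced at one atmosphere, and a cold sulfonic acid resin swaps K+ for H+ just before freeze-drying so that the labile acid form has little time to hydrolyse.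

Compound list
1 | 2,4,6-trihydroxybenzaldehyde | O=Cc1c(O)cc(O)cc1O | starting material
2 | benzyl bromide | BrCc1ccccc1 | starting material
3 | 2,4,6-tris(benzyloxy)benzaldehyde | O=Cc1c(OCc2ccccc2)cc(OCc2ccccc2)cc1OCc1ccccc1 | intermediate
4 | 4-(benzyloxy)benzaldehyde | O=Cc1ccc(OCc2ccccc2)cc1 | starting material
5 | dimethyl (1-diazo-2-oxopropyl)phosphonate | COP(=O)(OC)C(=[N+]=[N-])C(C)=O | starting material
6 | 1-(benzyloxy)-4-ethynylbenzene | C#Cc1ccc(OCc2ccccc2)cc1 | intermediate
7 | lithium [4-(benzyloxy)phenyl]acetylide (not isolated) | [Li]C#Cc1ccc(OCc2ccccc2)cc1 | intermediate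
8 | 1-[2,4,6-tris(benzyloxy)phenyl]-3-[4-(benzyloxy)phenyl]prop-2-yn-1-ol (racemic) | OC(C#Cc1ccc(OCc2ccccc2)cc1)c1c(OCc2ccccc2)cc(OCc2ccccc2)cc1OCc1ccccc1 | intermediate
9 | 1-[2,4,6-tris(benzyloxy)phenyl]-3-[4-(benzyloxy)phenyl]prop-2-yn-1-one | O=C(C#Cc1ccc(OCc2ccccc2)cc1)c1c(OCc2ccccc2)cc(OCc2ccccc2)cc1OCc1ccccc1 | intermediate
10 | iodine monochloride | ClI | starting material
11 | 1-benzyl-5,7-bis(benzyloxy)-2-[4-(benzyloxy)phenyl]-3-iodo-4-oxo-4H-chromen-1-ium chloride (not isolated) | O=C1C(I)=C(c2ccc(OCc3ccccc3)cc2)[O+](Cc2ccccc2)c2cc(OCc3ccccc3)cc(OCc3ccccc3)c21.[Cl-] | intermediate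
12 | 5,7-bis(benzyloxy)-2-[4-(benzyloxy)phenyl]-3-iodo-4H-chromen-4-one | O=c1c(I)c(-c2ccc(OCc3ccccc3)cc2)oc2cc(OCc3ccccc3)cc(OCc3ccccc3)c12 | intermediate
13 | {5,7-bis(benzyloxy)-2-[4-(benzyloxy)phenyl]-4-oxo-4H-chromen-3-yl}magnesium chloride (not isolated) | O=c1c([Mg]Cl)c(-c2ccc(OCc3ccccc3)cc2)oc2cc(OCc3ccccc3)cc(OCc3ccccc3)c12 | intermediate
14 | dimethyl {5,7-bis(benzyloxy)-2-[4-(benzyloxy)phenyl]-4-oxo-4H-chromen-3-yl}boronate (not isolated) | O=c1c(B(OC)OC)c(-c2ccc(OCc3ccccc3)cc2)oc2cc(OCc3ccccc3)cc(OCc3ccccc3)c12 | intermediate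
15 | 5,7-bis(benzyloxy)-2-[4-(benzyloxy)phenyl]-3-hydroxy-4H-chromen-4-one | O=c1c(O)c(-c2ccc(OCc3ccccc3)cc2)oc2cc(OCc3ccccc3)cc(OCc3ccccc3)c12 | intermediate
16 | sulfur trioxide–pyridine complex | [O-]S(=O)(=O)[n+]1ccccc1 | starting material
17 | pyridinium 5,7-bis(benzyloxy)-2-[4-(benzyloxy)phenyl]-4-oxo-4H-chromen-3-yl sulfate (not isolated) | O=c1c(OS(=O)(=O)[O-])c(-c2ccc(OCc3ccccc3)cc2)oc2cc(OCc3ccccc3)cc(OCc3ccccc3)c12.c1cc[nH+]cc1 | intermediate
18 | potassium 5,7-bis(benzyloxy)-2-[4-(benzyloxy)phenyl]-4-oxo-4H-chromen-3-yl sulfate | O=c1c(OS(=O)(=O)[O-])c(-c2ccc(OCc3ccccc3)cc2)oc2cc(OCc3ccccc3)cc(OCc3ccccc3)c12.[K+] | intermediate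
19 | potassium 5,7-dihydroxy-2-(4-hydroxyphenyl)-4-oxo-4H-chromen-3-yl sulfate (not isolated) | O=c1c(OS(=O)(=O)[O-])c(-c2ccc(O)cc2)oc2cc(O)cc(O)c12.[K+] | intermediate
20 | kaempferol 3-O-sulfate | O=c1c(OS(=O)(=O)O)c(-c2ccc(O)cc2)oc2cc(O)cc(O)c12 | target

Total step count: 8. Longest linear sequence: 7 (step 1 or step 2, then steps 3 to 8).

Steps most likely to fail

Step 5. Electrophilic C–H iodination of the alkoxy-rich rings A and B may compete with activation of the alkyne. ICl may add across the triple bond without ring closure, or the departing benzyl group may be transferred to an arene carbon. The fallback sets out from 9 and comes back at 14; it separates ring closure from C3 functionalisation.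
- MgBr2·OEt2 (1 equiv) in warm toluene–Et2O removes one benzyl group ortho to the carbonyl through chelation and should give 1-[2,4-bis(benzyloxy)-6-hydroxyphenyl]-3-[4-(benzyloxy)phenyl]prop-2-yn-1-one F1.
- Catalytic DMAP in DMF then brings about the 6-endo oxa-Michael closure to 5,7-bis(benzyloxy)-2-[4-(benzyloxy)phenyl]-4H-chromen-4-one F2.
- LDA in THF at −78 °C removes the C3 hydrogen to give 5,7-bis(benzyloxy)-2-[4-(benzyloxy)phenyl]-3-lithio-4H-chromen-4-one F3.
- B(OMe)3 converts F3 into boronate 14, from which the oxidative half of step 6 continues.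

Step 6. The C3 carbanion may expel the O1 phenoxide by β-elimination, which reopens ring C. The organometallic may be protonated, with net loss of iodine, or the Grignard reagent may attack the C4 carbonyl. The fallback sets out from 12 and comes back at 15, and it avoids any carbanion at C3.
- Miyaura borylation with B2pin2, PdCl2(dppf) and KOAc in dioxane at 80 °C should give 5,7-bis(benzyloxy)-2-[4-(benzyloxy)phenyl]-3-(4,4,5,5-tetramethyl-1,3,2-dioxaborolan-2-yl)-4H-chromen-4-one F4.
- NaBO3·4H2O in THF–H2O at rt then oxidises F4 to 15.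

Step 8. The threefold debenzylation may stall through poor solubility of the salt or residual nitrogen base on the catalyst, and the sulfate may be lost by slow hydrolysis during a prolonged reaction. The fallback sets out from 15 and comes back at 19; it deprotects first and relies on the innate reactivity order of the flavonol hydroxyls.
- H2 over Pd/C in THF–MeOH converts 15 into kaempferol F5.
- DCC and Bu4NHSO4 in pyridine at 4 °C, a carbodiimide-mediated sulfation known to take the 3-hydroxyl of flavonols first, should give tetrabutylammonium kaempferol 3-sulfate F6.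
- KOAc in MeOH precipitates the potassium salt 19, which goes on to the acid resin as in step 8.

Further compounds
F1 | step 5 | 1-[2,4-bis(benzyloxy)-6-hydroxyphenyl]-3-[4-(benzyloxy)phenyl]prop-2-yn-1-one | O=C(C#Cc1ccc(OCc2ccccc2)cc1)c1c(O)cc(OCc2ccccc2)cc1OCc1ccccc1
F2 | step 5 | 5,7-bis(benzyloxy)-2-[4-(benzyloxy)phenyl]-4H-chromen-4-one | O=c1cc(-c2ccc(OCc3ccccc3)cc2)oc2cc(OCc3ccccc3)cc(OCc3ccccc3)c12
F3 | step 5 | 5,7-bis(benzyloxy)-2-[4-(benzyloxy)phenyl]-3-lithio-4H-chromen-4-one | O=c1c([Li])c(-c2ccc(OCc3ccccc3)cc2)oc2cc(OCc3ccccc3)cc(OCc3ccccc3)c12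
F4 | step 6 | 5,7-bis(benzyloxy)-2-[4-(benzyloxy)phenyl]-3-(4,4,5,5-tetramethyl-1,3,2-dioxaborolan-2-yl)-4H-chromen-4-one | O=c1c(B4OC(C)(C)C(C)(C)O4)c(-c2ccc(OCc3ccccc3)cc2)oc2cc(OCc3ccccc3)cc(OCc3ccccc3)c12
F5 | step 8 | kaempferol | O=c1c(O)c(-c2ccc(O)cc2)oc2cc(O)cc(O)c12
F6 | step 8 | tetrabutylammonium kaempferol 3-sulfate | O=c1c(OS(=O)(=O)[O-])c(-c2ccc(O)cc2)oc2cc(O)cc(O)c12.CCCC[N+](CCCC)(CCCC)CCCC
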